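**Retrosynthetic overview**
1. 31 ⇐ (acetonide and benzyl ester cleavage; one-carbon Wittig homologation of C6=O to the 6β-acid) pentacyclic keto lactone 26 ⇐ (5-exo vinyl-radical closure of ring D, C16–C13) bridgehead enol lactone 25.
2. Feature used: rings C (C8, C9, C11, C12, C13, C14) and E (C10, C20, O, C12, C11, C9) share C9–C11–C12 as a 2-oxabicyclo[3.3.1]nonan-3-one whose ring oxygen sits on C12, so C12 is C2 of a butadiene C11=C12–C13=C14 carried as the enol ester of the C20 acid.
3. 25 ⇐ type 2 intramolecular Diels–Alder reaction of buta-1,3-dien-2-yl ester 24: the diene adds to C8=C9 of the ring B enone (bonds C9–C11 and C8–C14) and closes rings C and E together.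
4. 24 ⇐ enone acid 20 ⇐ trans-hydrindanone 15 ⇐ Δ5 keto diester 9 ⇐ cyclopentanone keto ester 3 + acrolein + benzyl diazoacetate (asymmetric Michael addition sets C10; Roskamp and Knoevenagel reactions build ring A).
5. Ring order: B (from 1), then A, then C and E in one step, D last.

Key step: step 16

Convention: gibberellane numbering throughout; α is the face of rings A/B that carries C19 and C20, β the opposite face (H5, H9, Me-18, O2, O3, C7, C15).
Protecting groups: C19 is carried as a benzyl ester and C20 as a 2-(trimethylsilyl)ethyl ester, so that neither has to be hydrolysed at its crowded carbonyl.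
Assumption: O-(phenanthren-9-yl)cupreine is taken to give (S)-5; should the sense be opposite, the cupreidine-derived pseudoenantiomer is used and nothing else changes.

**Route**

Step 1
Reactants: 1 methyl 2-oxocyclopentane-1-carboxylate; 2 2-(trimethylsilyl)ethanol
Product: 3 2-(trimethylsilyl)ethyl 2-oxocyclopentane-1-carboxylate
Conditions: DMAP (0.1 equiv), toluene, reflux, 4 Å sieves (MeOH removed)
Reagents that add atoms: none
Why: DMAP-catalysed transesterification of an enolisable β-keto ester installs the fluoride-labile ester that later frees the C20 acid alone; no stereocentre is involved.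

Step 2
Reactants: 3 2-(trimethylsilyl)ethyl 2-oxocyclopentane-1-carboxylate; 4 acrolein
Product: 5 2-(trimethylsilyl)ethyl (1S)-2-oxo-1-(3-oxopropyl)cyclopentane-1-carboxylate
Conditions: O-(phenanthren-9-yl)cupreine (C33H30N2O2, 10 mol%), CH2Cl2, −25 °C
Reagents that add atoms: none
Why: Cinchona-alkaloid-catalysed Michael addition of a cyclic α-substituted β-keto ester to acrolein, in which the quinuclidine nitrogen deprotonates 3 and the 6'-OH binds the enal, so that bond formation on one enol face sets the quaternary C10 as (S).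

Step 3
Reactants: 5 Michael adduct aldehyde; 6 benzyl diazoacetate
Product: 7 benzyl 3-oxo-5-[(1S)-2-oxo-1-{[2-(trimethylsilyl)ethoxy]carbonyl}cyclopentyl]pentanoate
Conditions: SnCl2 (10 mol%), CH2Cl2, 23 °C
Reagents that add atoms: none
Why: Roskamp reaction, in which the diazo carbon adds to the SnCl2-activated aldehyde and a 1,2-hydride shift with loss of N2 gives the β-keto ester (C3, C4, C19), while the hindered ring ketone does not react.

Step 4
Reactants: 7 keto β-keto ester
Product: 8 ring A/B enone diester (3-oxo; C4=C5; 19-benzyl ester; 20-TMSE ester)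
Conditions: piperidine (0.2 equiv), AcOH (0.2 equiv), toluene, reflux, Dean–Stark
Reagents that add atoms: none
Why: Intramolecular Knoevenagel condensation (the ring-closing half of a Robinson annulation), in which the acidic C4 methylene adds to the C5 ketone and dehydration closes ring A as the C4=C5 enone without touching C10.

Step 5
Reactants: 8 ring A/B enone diester
Product: 9 Δ5 keto diester (4β-Me; 4α-CO2Bn; 10α-CO2CH2CH2SiMe3; C5=C6)
Conditions: NaH, THF/DMF, 0 °C; MeI, 0 → 23 °C
Reagents that add atoms: iodomethane, CI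
Why: Deconjugative α-alkylation of the extended enolate formed by deprotonation at C6, in which MeI attacks C4 from the β face, anti to the angular 10α ester, and so sets C4 (Me β, C19 α) while the double bond moves to C5=C6.

Step 6
Reactants: 9 Δ5 keto diester
Product: 10 C2=C3 enol triflate of 9
Conditions: KN(SiMe3)2, THF, −78 °C; PhNTf2, −78 → 0 °C
Reagents that add atoms: N-phenylbis(trifluoromethanesulfonimide), O=S(=O)(N(c1ccccc1)S(=O)(=O)C(F)(F)F)C(F)(F)F
Why: Enolate O-triflation is regiodefined because C4 is quaternary and only C2 carries α-hydrogens.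

Step 7
Reactants: 10 enol triflate
Product: 11 2,5-diene diester (C2=C3 and C5=C6)
Conditions: Pd(OAc)2 (5 mol%), PPh3, Bu3N, HCO2H, DMF, 60 °C
Reagents that add atoms: none
Why: Palladium-catalysed formate reduction of an enol triflate (oxidative addition, formate exchange, decarboxylation, reductive elimination) replaces OTf by H and leaves both esters intact.

Step 8
Reactants: 11 2,5-diene diester
Product: 12 2β,3β-diol
Conditions: OsO4 (2 mol%), NMO, acetone/H2O, 0 → 23 °C
Reagents that add atoms: osmium tetroxide, O=[Os](=O)(=O)=O; N-methylmorpholine N-oxide, C[N+]1([O-])CCOCC1; water, O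
Why: Catalytic OsO4/NMO cis-dihydroxylation, which should take the cis-disubstituted C2=C3 bond over the trisubstituted C5=C6 bond buried between two quaternary carbons, and should enter from the β face, away from the 4α and 10α ester groups, to set C2 and C3.

Step 9
Reactants: 12 2β,3β-diol
Product: 13 2β,3β-acetonide
Conditions: Me2C(OMe)2, PPTS, acetone, 23 °C
Reagents that add atoms: 2,2-dimethoxypropane, COC(C)(C)OC
Why: Acid-catalysed transacetalisation of a cis-1,2-diol gives the dioxolane that masks both hydroxyls through the oxidations and enolate steps.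

Step 10
Reactants: 13 2β,3β-acetonide
Product: 14 6β-alcohol (5β-H; trans A/B fusion)
Conditions: BH3·THF, THF, 0 → 23 °C; NaOH, H2O2, 0 °C
Reagents that add atoms: hydrogen peroxide, OO
Why: Hydroboration–oxidation of the trisubstituted C5=C6 bond, with boron on the less substituted C6 and syn H–B addition from the β face, away from the 4α and 10α esters that flank C5, sets H5 β (trans ring fusion) and gives the 6β-alcohol.

Step 11
Reactants: 14 6β-alcohol
Product: 15 trans-hydrindan-6-one
Conditions: Dess–Martin periodinane, NaHCO3, CH2Cl2, 23 °C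
Reagents that add atoms: none
Why: Dess–Martin oxidation is neutral and fast, so the C5 stereocentre next to the new ketone should not epimerise.

Step 12
Reactants: 15 trans-hydrindan-6-one; 16 2,3-dibromopropene
Product: 17 8-(2-bromoprop-2-enyl) 6-ketone (C8 epimers)
Conditions: LiN(iPr)2, THF, −78 °C; 16, DMPU, −78 → −20 °C
Reagents that add atoms: none
Why: Kinetic enolate alkylation (SN2 at the allylic bromide) occurs at C8 because C5–H lies between two quaternary carbons, and the C8 configuration is irrelevant since it is removed in step 13.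

Step 13
Reactants: 17 8-(2-bromoprop-2-enyl) 6-ketone
Product: 19 ring B enone TMSE ester (C8=C9), via silyl enol ether 18 (not isolated)
Conditions: LiN(iPr)2, Me3SiCl, THF, −78 °C; then Pd(OAc)2 (1.1 equiv), MeCN, 23 °C
Reagents that add atoms: none
Why: Saegusa–Ito oxidation, in which the C6=C8 silyl enol ether 18 gives a palladium enolate that loses the ring C9 hydride to form the endocyclic C8=C9 enone, while the vinyl bromide is inert to divalent palladium at 23 °C.

Step 14
Reactants: 19 ring B enone TMSE ester
Product: 20 ring B enone C20 acid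
Conditions: Bu4NF, AcOH (1:1), THF, 0 → 23 °C
Reagents that add atoms: none
Why: Fluoride-induced fragmentation of the 2-(trimethylsilyl)ethyl ester (attack at silicon, loss of ethene) frees the neopentyl C20 acid without attack at its carbonyl, and the acetic acid buffer protects the C5 stereocentre α to the enone.

Step 15
Reactants: 20 ring B enone C20 acid; 22 2-(trimethylsilyloxy)buta-1,3-diene
Product: 24 ring A/B enone buta-1,3-dien-2-yl ester, via acid chloride 21 (not isolated), via lithium buta-1,3-dien-2-olate 23 (not isolated)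
Conditions: 20, 1-chloro-N,N,2-trimethylprop-1-en-1-amine, CH2Cl2, 0 → 23 °C; added at −78 °C to 23 (from 22, MeLi, THF, 0 °C)
Reagents that add atoms: none
Why: Neutral acid chloride formation followed by enolate O-acylation, which a hard, α-quaternary acyl chloride favours over C-acylation and which at −78 °C should outrun Michael addition to the enone, gives the enol ester without creating a stereocentre.

Step 16
Reactants: 24 ring A/B enone buta-1,3-dien-2-yl ester
Product: 25 tetracyclic bridgehead enol lactone (C12=C13; C11 and C14 α; C15 and H9 β)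
Conditions: BHT (0.1 equiv), 1,2-dichlorobenzene (0.005 M), 180 °C, sealed tube
Reagents that add atoms: none
Why: Proposed new method: the 2-acyloxydiene, tied to C10 through its own ester carbonyl (three tether atoms O, C20 and C10 between C12 and C9), is expected to add thermally across the enone C8=C9 bond in a concerted, asynchronous [4+2] step that bonds C11 to C9 and C14 to C8 and leaves the C12=C13 bridgehead enol lactone. The closest known reaction type is the type 2 intramolecular Diels–Alder reaction of 2-substituted dienes, which gives bicyclo[3.3.1]non-1-enes with three-atom carbon tethers and tolerates ester links in longer tethers; new here is an ester tether this short, which must react through its less stable E rotamer. Ring C closes as the cyclohexene of the cycloaddition, and ring E closes at the same time as the six-membered lactone in the 1,3-bridged (meta) mode, the only one a three-atom tether can reach. C9 and C8 are set by suprafacial addition to the α face, the face of C20, because the tether cannot span the β face, so C11 and C14 end up α and H9 and the bromoallyl carbon C15 β. The step needs meta regiochemistry, α-face delivery and intramolecular over intermolecular reaction; the tether length and the matched polarity (nucleophilic enol terminus C11 onto the enone β-carbon C9) secure the first, the position of C20 the second and high dilution the third. The strain stored in the C12=C13 bond is spent in step 17.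

Step 17
Reactants: 25 tetracyclic bridgehead enol lactone
Product: 26 pentacyclic 6-keto 20,12-lactone (16-methylidene)
Conditions: Bu3SnH (syringe pump), AIBN, benzene, 80 °C
Reagents that add atoms: none
Why: Tin hydride radical cyclisation, in which the C16 vinyl radical adds 5-exo-trig to C13 of the strained C12=C13 bond and the bridgehead α-acyloxy C12 radical takes hydrogen from Bu3SnH; C13 is fixed because C16 reaches it only across the ring C face that carries C15, and C12 because it remains a lactone bridgehead.

Step 18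
Reactants: 26 pentacyclic 6-keto 20,12-lactone
Product: 27 C6 methoxymethylidene enol ether (E/Z mixture)
Conditions: Ph3P(CH2OMe)Cl, KN(SiMe3)2, THF/toluene, 0 → 60 °C
Reagents that add atoms: (methoxymethyl)triphenylphosphonium chloride, COC[P+](c1ccccc1)(c1ccccc1)c1ccccc1.[Cl-]
Why: Wittig methoxymethylenation adds C7 to the C6 ketone, which is more electrophilic than the neopentyl lactone and benzyl ester carbonyls; no stereocentre is formed.

Step 19
Reactants: 27 enol ether
Product: 28 6β-carbaldehyde
Conditions: TsOH·H2O (cat.), acetone/H2O, 23 °C; then DBU, CH2Cl2, 23 °C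
Reagents that add atoms: water, O
Why: Acid hydrolysis of the enol ether in acetone (which keeps the acetonide) followed by base equilibration of the epimerisable aldehyde should place the formyl group on the β face of C6, trans to the quaternary C4 on C5.

Step 20
Reactants: 28 6β-carbaldehyde
Product: 29 7-oic acid 19-benzyl ester acetonide
Conditions: NaClO2, NaH2PO4, 2-methylbut-2-ene, t-BuOH/H2O, 0 → 23 °C
Reagents that add atoms: sodium chlorite, [Na+].[O-]Cl=O
Why: Pinnick oxidation converts the aldehyde to the acid without epimerising C6, and the alkene scavenger keeps hypochlorite away from the 16-methylidene group.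

Step 21
Reactants: 29 7-oic acid 19-benzyl ester acetonide
Product: 30 7,19-dioic acid acetonide
Conditions: NaSEt, DMF, 60 °C; aqueous HCl work-up
Reagents that add atoms: none
Why: SN2 dealkylation by thiolate at the benzylic carbon does not depend on the crowding at the C19 acyl carbon, and the lactone survives because its alkyl carbon C12 is a bridgehead and acyl attack is reversible.

Step 22
Reactants: 30 7,19-dioic acid acetonide
Product: 31 target (CNP0212122.1)
Conditions: AcOH/H2O (4:1), 45 °C
Reagents that add atoms: none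
Why: Mild acid-catalysed acetal hydrolysis frees the 2β,3β-diol under conditions too weak to protonate the 16-methylidene group or open the lactone.

**Compound list**
1 | methyl 2-oxocyclopentane-1-carboxylate | COC(=O)C1CCCC1=O | starting material
2 | 2-(trimethylsilyl)ethanol | C[Si](C)(C)CCO | starting material
3 | 2-(trimethylsilyl)ethyl 2-oxocyclopentane-1-carboxylate | C[Si](C)(C)CCOC(=O)C1CCCC1=O | intermediate
4 | acrolein (prop-2-enal) | C=CC=O | starting material
5 | 2-(trimethylsilyl)ethyl (1S)-2-oxo-1-(3-oxopropyl)cyclopentane-1-carboxylate | C[Si](C)(C)CCOC(=O)[C@]1(CCC=O)CCCC1=O | intermediate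
6 | benzyl diazoacetate | [N-]=[N+]=CC(=O)OCc1ccccc1 | starting material
7 | benzyl 3-oxo-5-[(1S)-2-oxo-1-{[2-(trimethylsilyl)ethoxy]carbonyl}cyclopentyl]pentanoate | C[Si](C)(C)CCOC(=O)[C@]1(CCC(=O)CC(=O)OCc2ccccc2)CCCC1=O | intermediate
8 | 4-benzyl 7a-[2-(trimethylsilyl)ethyl] (7aS)-5-oxo-2,3,5,6,7,7a-hexahydro-1H-indene-4,7a-dicarboxylate (3-oxo, C4=C5) | C[Si](C)(C)CCOC(=O)[C@]12CCCC1=C(C(=O)OCc3ccccc3)C(=O)CC2 | intermediate
9 | Δ5 keto diester: 3-oxo, 4β-methyl, 4α-CO2Bn (C19), 10α-CO2CH2CH2SiMe3 (C20), C5=C6 | C[Si](C)(C)CCOC(=O)[C@]12CCC=C1[C@](C)(C(=O)OCc3ccccc3)C(=O)CC2 | intermediate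
10 | enol triflate of 9: C2=C3, 3-OTf | C[Si](C)(C)CCOC(=O)[C@]12CCC=C1[C@](C)(C(=O)OCc3ccccc3)C(OS(=O)(=O)C(F)(F)F)=CC2 | intermediate
11 | 2,5-diene diester: C2=C3 and C5=C6 | C[Si](C)(C)CCOC(=O)[C@]12CCC=C1[C@](C)(C(=O)OCc3ccccc3)C=CC2 | intermediate
12 | 2β,3β-diol of 11 (C5=C6 kept) | C[Si](C)(C)CCOC(=O)[C@]12CCC=C1[C@](C)(C(=O)OCc3ccccc3)[C@@H](O)[C@@H](O)C2 | intermediate
13 | 2β,3β-O-isopropylidene derivative of 12 | C[Si](C)(C)CCOC(=O)[C@]12CCC=C1[C@](C)(C(=O)OCc3ccccc3)[C@@H](O4)[C@@H](OC4(C)C)C2 | intermediate
14 | 6β-alcohol: 5β-H, trans-fused rings A/B | C[Si](C)(C)CCOC(=O)[C@]12CC[C@@H](O)[C@@H]1[C@](C)(C(=O)OCc3ccccc3)[C@@H](O4)[C@@H](OC4(C)C)C2 | intermediate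
15 | trans-hydrindan-6-one: 5β-H, 6-oxo | C[Si](C)(C)CCOC(=O)[C@]12CCC(=O)[C@@H]1[C@](C)(C(=O)OCc3ccccc3)[C@@H](O4)[C@@H](OC4(C)C)C2 | intermediate
16 | 2,3-dibromopropene | C=C(Br)CBr | starting material
17 | 8-(2-bromoprop-2-enyl) derivative of 15 (C8 epimer mixture, C8 left undefined) | C[Si](C)(C)CCOC(=O)[C@]12CC(CC(Br)=C)C(=O)[C@@H]1[C@](C)(C(=O)OCc3ccccc3)[C@@H](O4)[C@@H](OC4(C)C)C2 | intermediate
18 | C6=C8 trimethylsilyl enol ether of 17 | C[Si](C)(C)CCOC(=O)[C@]12CC(CC(Br)=C)=C(O[Si](C)(C)C)[C@@H]1[C@](C)(C(=O)OCc3ccccc3)[C@@H](O4)[C@@H](OC4(C)C)C2 | intermediate (not isolated)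
19 | ring B enone: 6-oxo, C8=C9, 8-(2-bromoprop-2-enyl), 20-TMSE ester | C[Si](C)(C)CCOC(=O)[C@]12C=C(CC(Br)=C)C(=O)[C@@H]1[C@](C)(C(=O)OCc3ccccc3)[C@@H](O4)[C@@H](OC4(C)C)C2 | intermediate
20 | ring B enone C20 carboxylic acid | OC(=O)[C@]12C=C(CC(Br)=C)C(=O)[C@@H]1[C@](C)(C(=O)OCc3ccccc3)[C@@H](O4)[C@@H](OC4(C)C)C2 | intermediate
21 | C20 acid chloride of 20 | ClC(=O)[C@]12C=C(CC(Br)=C)C(=O)[C@@H]1[C@](C)(C(=O)OCc3ccccc3)[C@@H](O4)[C@@H](OC4(C)C)C2 | intermediate (not isolated)
22 | 2-(trimethylsilyloxy)buta-1,3-diene | C=CC(=C)O[Si](C)(C)C | starting material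
23 | lithium buta-1,3-dien-2-olate | [Li]OC(=C)C=C | intermediate (not isolated)
24 | buta-1,3-dien-2-yl ester of 20 (Diels–Alder precursor) | C=CC(=C)OC(=O)[C@]12C=C(CC(Br)=C)C(=O)[C@@H]1[C@](C)(C(=O)OCc3ccccc3)[C@@H](O4)[C@@H](OC4(C)C)C2 | intermediate
25 | tetracyclic bridgehead enol lactone: C12=C13, C9–C11 and C8–C14 bonds on the α face, 6-oxo, 8β-(2-bromoprop-2-enyl) | C=C(Br)C[C@]23CC=C1C[C@H]2[C@@]2(C[C@H](O4)[C@H](OC4(C)C)[C@@](C)(C(=O)OCc5ccccc5)[C@H]2C3=O)C(=O)O1 | intermediate
26 | pentacyclic 6-keto 20,12-lactone: rings A–E, 16-methylidene, 19-benzyl ester, 2β,3β-acetonide | C=C1C[C@]23C[C@H]1[C@@H]1C[C@H]2[C@@]2(C[C@H](O4)[C@H](OC4(C)C)[C@@](C)(C(=O)OCc5ccccc5)[C@H]2C3=O)C(=O)O1 | intermediate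
27 | C6 methoxymethylidene enol ether of 26 (E/Z mixture) | C=C1C[C@]23C[C@H]1[C@@H]1C[C@H]2[C@@]2(C[C@H](O4)[C@H](OC4(C)C)[C@@](C)(C(=O)OCc5ccccc5)[C@H]2C3=COC)C(=O)O1 | intermediate
28 | 6β-carbaldehyde (C7 aldehyde) | C=C1C[C@]23C[C@H]1[C@@H]1C[C@H]2[C@@]2(C[C@H](O4)[C@H](OC4(C)C)[C@@](C)(C(=O)OCc5ccccc5)[C@H]2[C@@H]3C=O)C(=O)O1 | intermediate
29 | 7-oic acid, 19-benzyl ester, 2β,3β-acetonide | C=C1C[C@]23C[C@H]1[C@@H]1C[C@H]2[C@@]2(C[C@H](O4)[C@H](OC4(C)C)[C@@](C)(C(=O)OCc5ccccc5)[C@H]2[C@@H]3C(=O)O)C(=O)O1 | intermediate
30 | 7,19-dioic acid, 2β,3β-acetonide | C=C1C[C@]23C[C@H]1[C@@H]1C[C@H]2[C@@]2(C[C@H](O4)[C@H](OC4(C)C)[C@@](C)(C(=O)O)[C@H]2[C@@H]3C(=O)O)C(=O)O1 | intermediate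
31 | CNP0212122.1: 2β,3β-dihydroxygibberell-16-ene-7,19,20-trioic acid 20,12-lactone | C=C1C[C@]23C[C@H]1[C@@H]1C[C@H]2[C@@]2(C[C@H](O)[C@H](O)[C@@](C)(C(=O)O)[C@H]2[C@@H]3C(=O)O)C(=O)O1 | target

**Step count and risks**
Total steps: 22. Longest linear sequence: 22 steps (1 to 31).

Steps most likely to fail:

1. Step 16 (the one step beyond precedent). The cycloaddition may not start, because the transition state must pay for the bridgehead C12=C13 bond and for the E ester rotamer; on prolonged heating the dienyl ester could then be lost to polymerisation or intermolecular addition. The fallback sets out from acid 20 and comes back at 26. Acid 20 would be silylated with dichlorodi(propan-2-yl)silane and imidazole, then treated with lithium buta-1,3-dien-2-olate to give the mixed acyloxy(dienyloxy)silane F1. Its five-atom tether (O, Si, O, C20, C10) lies in the range where type 2 intramolecular Diels–Alder reactions with disposable silicon tethers are established, so heating in toluene should give the silicon-bridged silyl enol ether cycloadduct F2 with the same α-face delivery and meta regiochemistry. Bu3SnH and AIBN would close ring D by vinyl radical addition to C13 of the silyl enol ether to give the ring D-closed silyl-bridged ketone F3. HF·pyridine would then release the 12-hydroxy C20 acid F4, with its hydroxyl on the C20 side of ring C. Lactonisation of F4 (2,4,6-trichlorobenzoyl chloride, Et3N, DMAP, if not spontaneous) gives 26.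

2. Step 18. The bulky ylide may act as a base at C5–H (enolisation and epimerisation) or attack the lactone, instead of adding to the C6 carbonyl, which lies between the quaternary C8 and a doubly neopentyl C5. The fallback sets out from 26 and comes back at 27. Lithiated (methoxymethyl)trimethylsilane (s-BuLi, THF, −78 °C) is a small, strongly nucleophilic carbanion and should add to the ketone to give the β-hydroxysilane F5. Peterson elimination of F5 with KH in THF gives enol ether 27.

3. Step 15. The lithium dienolate may add to the enone in Michael fashion or be C-acylated, and the hindered acid chloride may react too slowly at −78 °C for the enol ester to form cleanly. The fallback sets out from 20 and comes back at 24 without the acid chloride or any enolate. Ruthenium-catalysed Markovnikov addition of the carboxylic acid to but-1-en-3-yne ([RuCl2(p-cymene)]2, tri(2-furyl)phosphine, Na2CO3, toluene, 50 °C) would give the buta-1,3-dien-2-yl ester 24 directly. This fallback makes no new compound (F0).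

**Further compounds**
F1 | step 16 | di(propan-2-yl)silyl mixed acyloxy(buta-1,3-dien-2-yloxy) derivative of acid 20 | C=CC(=C)O[Si](C(C)C)(C(C)C)OC(=O)[C@]12C=C(CC(Br)=C)C(=O)[C@@H]1[C@](C)(C(=O)OCc3ccccc3)[C@@H](O4)[C@@H](OC4(C)C)C2
F2 | step 16 | silicon-bridged cycloadduct: C12=C13 silyl enol ether, C9–C11 and C8–C14 bonds on the α face | C=C(Br)C[C@]23CC=C1C[C@H]2[C@@]2(C[C@H](O4)[C@H](OC4(C)C)[C@@](C)(C(=O)OCc5ccccc5)[C@H]2C3=O)C(=O)O[Si](C(C)C)(C(C)C)O1
F3 | step 16 | ring D-closed silyl-bridged ketone: 16-methylidene, C12–O–Si–O–C20 bridge | C=C1C[C@]23C[C@H]1[C@@H]1C[C@H]2[C@@]2(C[C@H](O4)[C@H](OC4(C)C)[C@@](C)(C(=O)OCc5ccccc5)[C@H]2C3=O)C(=O)O[Si](C(C)C)(C(C)C)O1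
F4 | step 16 | 12-hydroxy C20 acid (hydroxyl on the C20 side of ring C) | C=C1C[C@]23C[C@H]1[C@@H](O)C[C@H]2[C@@]2(C[C@H](O4)[C@H](OC4(C)C)[C@@](C)(C(=O)OCc5ccccc5)[C@H]2C3=O)C(=O)O
F5 | step 18 | β-hydroxysilane: 6-hydroxy-6-[methoxy(trimethylsilyl)methyl] adduct of 26 (mixture at C6 and the side-chain carbon) | C=C1C[C@]23C[C@H]1[C@@H]1C[C@H]2[C@@]2(C[C@H](O4)[C@H](OC4(C)C)[C@@](C)(C(=O)OCc5ccccc5)[C@H]2C3(O)C(OC)[Si](C)(C)C)C(=O)O1
F0 | step 15 | none | none
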